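**Remarks on the chemistry (assumptions)**

- Enol-containing compounds (8, 9, 12) are written as one tautomer, and CIP letters refer to that tautomer. For 8 the quaternary carbon reads R in the form drawn and would read S in the tautomer with the other ring carbonyl; the spatial arrangement is the same.
- The pseudoenantiomer of the cinchona salt in step 5 that induces the C5 configuration of the target is fixed in a first screen.

**Core numbering (all bicyclic and cage compounds)**

C1 benzoyl bridgehead, C2 (C–O), C3 (prenylated), C4 (C=O), C5 prenylated bridgehead, C6 (CH2), C7 (CH), C8 (CMe2), C9 bridging C=O, C10–C13 the chain on C7. Ring A is C1–C5 with C9; ring B is C1, C9, C5, C6, C7, C8.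

**Compound numbers**

| No. | Compound |
|---|---|
| 1 | 2,4,6-trihydroxybenzophenone |
| 2 | prenyl bromide |
| 3 | 3,5-diprenyl-2,4,6-trihydroxybenzophenone (clusiaphenone B) |
| 4 | diethyl isopropylidenemalonate |
| 5 | 2-(propan-2-ylidene)propane-1,3-diol |
| 6 | 2-(hydroxymethyl)-3-methylbut-2-enal |
| 7 | 2-(bromomethyl)-3-methylbut-2-enal |
| 8 | C5-alkylated dearomatised dienone enal (precursor of the key step) |
| 9 | bicyclic 7-endo aldehyde, neutral vinylogous acid (not isolated, step 6) |
| 10 | hydroxyadamantane trione (product of the key step) |
| 11 | potassium diketonate of the bicyclic 7-endo aldehyde (not isolated, step 7) |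
| 12 | bicyclic vinylogous acid with 7-endo 2-methoxyethenyl group |
| 13 | its C2 methyl ether |
| 14 | 7-endo acetaldehyde |
| 15 | (E)-enal |
| 16 | (E)-allylic alcohol |
| 17 | target |

## Analysis of the target

The target is a type A polyprenylated acylphloroglucinol built on a bicyclo[3.3.1]non-2-ene-4,9-dione: ring A (C1–C5 and C9) is a dearomatised, O-methylated phloroglucinol and ring B (C1, C9, C5, C6, C7, C8) is a cyclohexanone bridged across it. It has three stereocentres, C1 (R), C5 (S) and C7 (S); the two bridgeheads are locked to each other by the bicycle, so only the absolute configuration of one bridgehead and the orientation at C7 need separate control. The C7 substituent is an (E)-4-acetoxy-3-methylbut-2-enyl chain, an oxidised prenyl group, and it stands endo, on the face of ring B that looks towards C3. Sensitive groups are the three trisubstituted alkenes (strong acid, electrophilic oxidants), the allylic acetate, the C2 methyl enol ether with its possible C4 regioisomer, and the non-enolisable tricarbonyl array at C1, which nucleophiles can cleave by retro-Claisen reaction. The difficulty lies in the adjacent quaternary carbons C1 and C8, with the benzoyl group on the bridgehead, and in placing the C7 chain in the more crowded endo position. The plan rests on that endo chain: its first carbon C10 lies within bonding distance of C3, so a temporary C3–C10 bond turns the bicycle into an adamantane that can be built first and opened later.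

## Retrosynthetic reasoning

**Acetate.** The ester C–O bond of 17 is cut last, giving allylic alcohol 16. The acetate is thereby kept out of every basic, hydridic or nucleophilic step.

**Trisubstituted alkene.** 16 is taken back through enal 15 to aldehyde 14 by cutting the C11=C12 double bond. An E-selective Wittig olefination with a stabilised ylide sets the geometry, and 1,2-reduction of the enal gives the CH2O terminus. No late allylic oxidation is needed, which could not tell three similar alkenes apart.

**One-carbon homologation and methyl ether.** 14 arises by hydrolysis of the side-chain enol ether of 13, and 13 by O-methylation of vinylogous acid 12. The methyl group is placed before the aldehyde is unmasked, because a free C2/C4 enol next to an endo CH2–CHO group could add through C3 to that aldehyde and close a homoadamantane. The methyl ether removes that nucleophile and spares the later ylide and acetylation steps an acidic enol. The price is that the methylation may not distinguish the two enol oxygens.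

**Opening the cage.** 12 is traced to hydroxyadamantane 10. In the forward direction the alkoxide of 10 undergoes retro-aldol cleavage of C3–C10. This releases C10 as an aldehyde on the endo face of C7, in the form of the potassium diketonate 11, and a Wittig methoxymethylenation captures it at once as C10=C11. The cage thus supplies the endo geometry, and its opening supplies the first chain carbon.

**Key disconnection.** 10 is cut at C1–C8 and C3–C10, giving the monocyclic dienone enal 8; the ring-B-closed aldehyde 9 lies between them. Both bonds come from one enal unit: C8 is its β-carbon and C10 its carbonyl carbon. The forward reaction has to join two quaternary carbons (C1 and C8) and choose C1 over C3 for that bond; the cage closure then fixes C7.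

**Quaternary carbon.** 8 is cut at C5–C6, giving the symmetric phenol 3 and allylic bromide 7. The two faces at each prenylated ring carbon of 3 are enantiotopic, so a chiral ammonium counter-ion can decide which one is alkylated. Alkylation there gives a product that cannot re-aromatise.

**Building blocks.** 3 comes from 1 and 2 by double C-prenylation. 7 comes from 4 through diol 5 and hydroxy enal 6 (reduction, mono-oxidation, bromination). All ring A substituents of the target except the methyl group are thus present after the first step.

## Alternatives that were turned down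

**Alternative 1: desymmetrising cyclopropanation and ring opening.**
- Disconnection: ring B is cut at C5–C6. The precursor is the symmetric diene diazoketone A1, a 2,6-dimethoxycyclohexa-2,5-dienyl unit whose sp3 carbon (C1 of the core) carries the C8(CH3)2–C7(=O)–C6 diazomethyl ketone arm.
- Key step: a copper carbene with a chiral ligand adds to one of the two enantiotopic enol ether double bonds (C5=C9). The donor–acceptor cyclopropane then opens at C6–C9, which leaves C5–C6 in place and gives the bicyclic ketone A2.
- For it: catalytic desymmetrisation of a symmetric diene is a well-understood way to set absolute configuration, and on that point it is probably stronger than the ion-pair control of step 5. C8 is quaternary before ring B closes, and no acid-sensitive prenyl group is present.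
- Against it: A2 carries hydrogen at C1, C3 and C5, a methylene at C4 and a ketone at C7. The target then needs two bridgehead substitutions (benzoyl at C1 beside the CMe2 carbon, prenyl at C5), C3 prenylation, oxidation at C4, and conversion of the C7 ketone into an endo chain. Each has its own selectivity problem, and the C1 benzoylation beside C8 is the hardest.
- Comparison: the chosen route carries the benzoyl and both prenyl groups from step 1 and makes two rings and two skeletal bonds in one step from a five-step precursor. It is clearly shorter, though it gives up some certainty in enantiocontrol.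

**Alternative 2: benzannulation to a differentiated phloroglucinol, then dearomatisation.**
- Disconnection: ring A is built as an arene from cyclobutenone A3 and methoxyethyne A4, forming C9–C1 and C2–C3.
- Key step: thermal Danheiser benzannulation (ring opening of A3 to a vinylketene, [2+2] addition of A4, ring opening, six-electron closure) gives phenol A5. In A5 the C2 oxygen already carries the methyl group and the C4 oxygen a silyl group.
- For it: the C2/C4 oxygen problem is solved from the outset. On this point it is stronger than the chosen route, whose methylation in step 8 is not expected to distinguish the two enol oxygens.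
- Against it: the key step builds neither ring B nor any stereocentre. A3 needs its own multi-step preparation. C1 is unsubstituted in A5, so the benzoyl group, the quaternary C5, the C1–C8 bond and C7 all remain to be made. The pre-installed methyl ether is also incompatible with the cage device, since a C3–C10 aldol from a C2 methyl enol ether ends in a C2 ketone and loses the methyl group.
- Comparison: it tidies up the last selectivity problem of the chosen route but leaves the central problems open and adds steps before them. The chosen strategy accepts one chromatographic separation and a recycling loop in exchange for a direct solution of the skeleton and of C7.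

**Alternative 3: oxidative ring expansion of a fused hydrindanedione.**
- Disconnection: the C1–C8 bond is made by a 1,2-shift. The precursor is the cis-fused hydroxy hydrindanedione A6, in which C8 is bonded to the carbinol carbon C9 and the five-membered ring is C5, C6, C7, C8, C9.
- Key step: PhI(OAc)2 attacks the enolised dione at C1, and C8 migrates from C9 to C1 as C9 becomes the bridging ketone. The five-membered ring expands to ring B and gives trione A7.
- For it: C5, C7 and the complete, protected C7 chain are set on a simple cis-hydrindane by substrate control before the bicycle exists. No cage has to be opened and no chain built late, so on chain construction it is stronger than the chosen route. The C1–C8 bond forms by intramolecular migration and not by addition between two crowded centres.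
- Against it: in A6 the unsubstituted C3 between the two carbonyls is the more nucleophilic site for the oxidant, so attack at C1 is not assured. C5 competes with C8 as the migrating group. The oxidant is electrophilic towards the prenyl and chain alkenes. A7 still lacks the bridgehead benzoyl at C1 (beside the quaternary C8) and the C3 prenyl group, and A6 needs a longer stereoselective synthesis of its own.
- Comparison: more steps in total, with two uncertain selectivities in the key step and a hard bridgehead acylation afterwards. The chosen route has one demanding step, its substrate is available quickly, and its C7 geometry is enforced by the cage.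

Key step: step 6

## Route

Step 1
Reactants: 1 2,4,6-trihydroxybenzophenone; 2 prenyl bromide (1-bromo-3-methylbut-2-ene)
Product: 3 [2,4,6-trihydroxy-3,5-bis(3-methylbut-2-enyl)phenyl](phenyl)methanone (clusiaphenone B)
Conditions: 2 (2.1 equiv), 10% aq KOH, 0 °C
Reagents that add atoms: none
Why: In water the phenoxide of 1 is C-alkylated at its two free ring positions by the allylic bromide (double C-prenylation of an acylphloroglucinol); mono- and over-alkylated material is removed by chromatography.

Step 2
Reactants: 4 diethyl 2-(propan-2-ylidene)propanedioate (diethyl isopropylidenemalonate)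
Product: 5 2-(propan-2-ylidene)propane-1,3-diol
Conditions: i-Bu2AlH (4.5 equiv), CH2Cl2, −78 °C to 0 °C; aq KNaC4H4O6 work-up
Reagents that add atoms: none
Why: The aluminium hydride reduces both conjugated ester groups in the 1,2-sense to the allylic diol, and the tetrasubstituted alkene is too hindered for conjugate reduction.

Step 3
Reactants: 5 2-(propan-2-ylidene)propane-1,3-diol
Product: 6 2-(hydroxymethyl)-3-methylbut-2-enal
Conditions: MnO2 (activated, excess), CH2Cl2, rt, followed closely and stopped at the mono-aldehyde
Reagents that add atoms: none
Why: MnO2 oxidises allylic alcohols; after the first oxidation the remaining carbinol sits on an electron-poor alkene and should react more slowly, which allows the desymmetrising mono-oxidation.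

Step 4
Reactants: 6 2-(hydroxymethyl)-3-methylbut-2-enal
Product: 7 2-(bromomethyl)-3-methylbut-2-enal
Conditions: CBr4, PPh3, CH2Cl2, 0 °C; used freshly prepared
Reagents that add atoms: carbon tetrabromide, BrC(Br)(Br)Br
Why: Appel bromination of a primary allylic alcohol under neutral conditions; the enal is untouched and no allylic transposition is possible because the other alkene terminus is fully substituted.

Step 5
Reactants: 3 clusiaphenone B; 7 2-(bromomethyl)-3-methylbut-2-enal
Product: 8 2-{[(1R)-3-benzoyl-2,4-dihydroxy-1,5-bis(3-methylbut-2-enyl)-6-oxocyclohexa-2,4-dien-1-yl]methyl}-3-methylbut-2-enal (quaternary ring carbon = C5 of the core numbering)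
Conditions: N-(9-anthracenylmethyl)cinchonidinium or N-(9-anthracenylmethyl)cinchoninium chloride (20 mol %, one pseudoenantiomer, selected for the R dienone), CsOH·H2O (4 equiv), CH2Cl2, 4 Å molecular sieves, −50 °C
Reagents that add atoms: none
Why: Alkylative dearomatisation by direct SN2 displacement at the primary allylic bromide (the CMe2 terminus excludes the addition–elimination pathway); attack at a prenyl-bearing ring carbon gives a dienone that cannot re-aromatise. The two faces at each prenylated carbon of the phenoxide are enantiotopic, and the tight ion pair with the chiral ammonium cation is relied on to select one of them, which sets C5 (asymmetric phase-transfer alkylation).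

Step 6
Reactants: 8 C5-alkylated dearomatised dienone enal
Product: 10 (1R,3R,5S,7S,10S)-1-benzoyl-10-hydroxy-8,8-dimethyl-3,5-bis(3-methylbut-2-enyl)tricyclo[3.3.1.1(3,7)]decane-2,4,9-trione, via bicyclic endo aldehyde 9 (not isolated)
Conditions: conc. aq HCl (excess), THF, 0 °C to rt
Reagents that add atoms: none
Why: Protonation of the enal carbonyl of 8 gives a 1-hydroxyallyl cation with most of its charge at the tertiary carbon C8; the enol carbon C1 of the chelated benzoyl-dione unit adds to C8 in a 6-(enolendo)-endo-trig conjugate addition, which closes ring B, joins the quaternary carbons C1 and C8 and leaves C7 as an enol. Ketonisation gives aldehyde 9 and its C7 epimer, which interconvert through that enol; only the endo aldehyde can reach the diketone carbon C3, and a 6-(enolendo)-exo-trig aldol addition of C3 to C10 closes the cage. The closest known reaction type is the acid-promoted annulation of alkylated, dearomatised acylphloroglucinols with enals to hydroxyadamantanes. C5 comes from 8 and dictates C1, because the tether can only bridge the ring face on which it stands; C7 is fixed endo by the C3–C10 bond; C3 follows from the cage geometry; C10 should settle under aldol reversibility with its hydroxyl on the C6 side, away from the axial methyl group on C8. The selectivity needed is C1 rather than C3 as the carbon that captures C8, although C3 is the more electron-rich enol carbon and the inverse cage (C3–C8, C1–C10) is geometrically possible. The required sense rests on reversibility: the conjugate addition joins two quaternary carbons and can revert through the tertiary cation; the C1 adduct is closed by the diketone carbon C3 in a strongly favourable aldol step; the inverse cage would have to be closed by the benzoyl-bearing tricarbonyl carbon, whose chelated enol is much more stabilised and should give only a weak, reversible aldol bond, so that material drains into 10. The wet, chloride-containing medium is chosen so that the prenyl groups are not drawn into cationic cyclisations.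

Step 7
Reactants: 10 hydroxyadamantane trione
Product: 12 (1R,5S,7R)-1-benzoyl-2-hydroxy-7-(2-methoxyethenyl)-8,8-dimethyl-3,5-bis(3-methylbut-2-enyl)bicyclo[3.3.1]non-2-ene-4,9-dione (E/Z mixture at the enol ether), via potassium diketonate of the endo aldehyde 11 (not isolated)
Conditions: Ph3P(CH2OMe)Cl (5 equiv), KOt-Bu (6 equiv), THF, 0 °C; then 10, −40 °C to rt; aq KH2PO4 work-up, crude product used directly
Reagents that add atoms: (methoxymethyl)triphenylphosphonium chloride (as its ylide), COC[P+](c1ccccc1)(c1ccccc1)c1ccccc1.[Cl-]
Why: The one equivalent of KOt-Bu left over after ylide formation deprotonates the C10 hydroxyl, and the alkoxide undergoes retro-aldol cleavage of C3–C10, driven by formation of the stabilised diketonate; the endo aldehyde, set free as its potassium salt 11, is olefinated at once by the ylide already present (retro-aldol with in situ Wittig trapping), and the mildly acidic work-up returns the vinylogous acid. The configuration at C7 is that of the cage, and the negative charge of the diketonate should slow enolisation of the aldehyde towards C7 before it is captured.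

Step 8
Reactants: 12 bicyclic vinylogous acid with 7-endo 2-methoxyethenyl group
Product: 13 (1R,5S,7R)-1-benzoyl-2-methoxy-7-(2-methoxyethenyl)-8,8-dimethyl-3,5-bis(3-methylbut-2-enyl)bicyclo[3.3.1]non-2-ene-4,9-dione (E/Z mixture at the enol ether)
Conditions: Me3SiCHN2 (2 equiv), MeOH/toluene (1:4), 0 °C to rt; chromatography on Et3N-deactivated silica
Reagents that add atoms: (trimethylsilyl)diazomethane, C[Si](C)(C)C=[N+]=[N-]
Why: O-Methylation of the acidic vinylogous acid by diazomethane released from the silyl diazoalkane in methanol; both enol oxygens can react, so methylation at the C4 oxygen is expected to compete and the C2 methyl ether is isolated by chromatography. Methylation at this stage removes the nucleophilic C3 enol before the side-chain aldehyde is unmasked.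

Step 9
Reactants: 13 C2 methyl ether
Product: 14 2-[(1R,5S,7R)-1-benzoyl-2-methoxy-8,8-dimethyl-3,5-bis(3-methylbut-2-enyl)-4,9-dioxobicyclo[3.3.1]non-2-en-7-yl]acetaldehyde
Conditions: 2 M aq HCl/THF (1:5), 0 °C to rt, short reaction time
Reagents that add atoms: water, O
Why: Acid hydrolysis of the simple enol ether by C-protonation; the C2 methyl ether is a hindered vinylogous ester, deactivated towards C-protonation by the C4 carbonyl, and should hydrolyse far more slowly, so the selectivity rests on this rate difference. The mild, aqueous conditions are chosen to spare the prenyl groups.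

Step 10
Reactants: 14 7-endo acetaldehyde
Product: 15 (2E)-4-[(1R,5S,7S)-1-benzoyl-2-methoxy-8,8-dimethyl-3,5-bis(3-methylbut-2-enyl)-4,9-dioxobicyclo[3.3.1]non-2-en-7-yl]-2-methylbut-2-enal
Conditions: Ph3P=C(CH3)CHO (1.5 equiv), toluene, 80 °C
Reagents that add atoms: 2-(triphenylphosphoranylidene)propanal, CC(C=O)=P(c1ccccc1)(c1ccccc1)c1ccccc1
Why: Wittig olefination with a stabilised ylide gives the trisubstituted alkene under thermodynamic control with the chain trans to the formyl group (E); the ylide reacts with the unhindered aldehyde and not with the hindered ketones or the less electrophilic product enal.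

Step 11
Reactants: 15 (E)-enal
Product: 16 (1R,5S,7S)-1-benzoyl-7-[(2E)-4-hydroxy-3-methylbut-2-enyl]-2-methoxy-8,8-dimethyl-3,5-bis(3-methylbut-2-enyl)bicyclo[3.3.1]non-2-ene-4,9-dione
Conditions: NaBH4, CeCl3·7H2O, MeOH/THF, −78 °C
Reagents that add atoms: none
Why: Luche reduction gives clean 1,2-reduction of the enal; at low temperature the C9 and benzoyl ketones, both flanked by quaternary carbons, and the vinylogous ester carbonyl should not compete.

Step 12
Reactants: 16 (E)-allylic alcohol
Product: 17 (2E)-4-[(1R,5S,7S)-1-benzoyl-2-methoxy-8,8-dimethyl-3,5-bis(3-methylbut-2-enyl)-4,9-dioxobicyclo[3.3.1]non-2-en-7-yl]-2-methylbut-2-enyl acetate (target, CNP0256662.1)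
Conditions: Ac2O, pyridine, DMAP (cat.), CH2Cl2, 0 °C to rt
Reagents that add atoms: acetic anhydride, CC(=O)OC(C)=O
Why: Acylation of the only hydroxyl group in the molecule; no enolisable or acidic site is left to compete.

## Compound list

1 | 2,4,6-trihydroxybenzophenone | O=C(c1ccccc1)c1c(O)cc(O)cc1O | starting material
2 | prenyl bromide (1-bromo-3-methylbut-2-ene) | CC(C)=CCBr | starting material
3 | [2,4,6-trihydroxy-3,5-bis(3-methylbut-2-enyl)phenyl](phenyl)methanone (clusiaphenone B) | O=C(c1ccccc1)c1c(O)c(CC=C(C)C)c(O)c(CC=C(C)C)c1O | intermediate
4 | diethyl 2-(propan-2-ylidene)propanedioate | CCOC(=O)C(=C(C)C)C(=O)OCC | starting material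
5 | 2-(propan-2-ylidene)propane-1,3-diol | CC(C)=C(CO)CO | intermediate
6 | 2-(hydroxymethyl)-3-methylbut-2-enal | CC(C)=C(CO)C=O | intermediate
7 | 2-(bromomethyl)-3-methylbut-2-enal | CC(C)=C(CBr)C=O | intermediate
8 | 2-{[(1R)-3-benzoyl-2,4-dihydroxy-1,5-bis(3-methylbut-2-enyl)-6-oxocyclohexa-2,4-dien-1-yl]methyl}-3-methylbut-2-enal | O=C1C(CC=C(C)C)=C(O)C(C(=O)c2ccccc2)=C(O)[C@@]1(CC=C(C)C)CC(C=O)=C(C)C | intermediate
9 | (1R,5S,7S)-1-benzoyl-2-hydroxy-8,8-dimethyl-3,5-bis(3-methylbut-2-enyl)-4,9-dioxobicyclo[3.3.1]non-2-ene-7-carbaldehyde (7-endo) | OC1=C(CC=C(C)C)C(=O)[C@]2(CC=C(C)C)C[C@H](C=O)C(C)(C)[C@@]1(C(=O)c1ccccc1)C2=O | intermediate (not isolated)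
10 | (1R,3R,5S,7S,10S)-1-benzoyl-10-hydroxy-8,8-dimethyl-3,5-bis(3-methylbut-2-enyl)tricyclo[3.3.1.1(3,7)]decane-2,4,9-trione | O=C1[C@@]3(CC=C(C)C)C(=O)[C@]2(CC=C(C)C)C[C@H]([C@@H]3O)C(C)(C)[C@@]1(C(=O)c1ccccc1)C2=O | intermediate
11 | potassium (1R,5S,7S)-1-benzoyl-7-formyl-8,8-dimethyl-3,5-bis(3-methylbut-2-enyl)-4,9-dioxobicyclo[3.3.1]non-2-en-2-olate (7-endo) | [K+].[O-]C1=C(CC=C(C)C)C(=O)[C@]2(CC=C(C)C)C[C@H](C=O)C(C)(C)[C@@]1(C(=O)c1ccccc1)C2=O | intermediate (not isolated)
12 | (1R,5S,7R)-1-benzoyl-2-hydroxy-7-(2-methoxyethenyl)-8,8-dimethyl-3,5-bis(3-methylbut-2-enyl)bicyclo[3.3.1]non-2-ene-4,9-dione (E/Z mixture) | OC1=C(CC=C(C)C)C(=O)[C@]2(CC=C(C)C)C[C@H](C=COC)C(C)(C)[C@@]1(C(=O)c1ccccc1)C2=O | intermediate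
13 | (1R,5S,7R)-1-benzoyl-2-methoxy-7-(2-methoxyethenyl)-8,8-dimethyl-3,5-bis(3-methylbut-2-enyl)bicyclo[3.3.1]non-2-ene-4,9-dione (E/Z mixture) | COC1=C(CC=C(C)C)C(=O)[C@]2(CC=C(C)C)C[C@H](C=COC)C(C)(C)[C@@]1(C(=O)c1ccccc1)C2=O | intermediate
14 | 2-[(1R,5S,7R)-1-benzoyl-2-methoxy-8,8-dimethyl-3,5-bis(3-methylbut-2-enyl)-4,9-dioxobicyclo[3.3.1]non-2-en-7-yl]acetaldehyde | COC1=C(CC=C(C)C)C(=O)[C@]2(CC=C(C)C)C[C@H](CC=O)C(C)(C)[C@@]1(C(=O)c1ccccc1)C2=O | intermediate
15 | (2E)-4-[(1R,5S,7S)-1-benzoyl-2-methoxy-8,8-dimethyl-3,5-bis(3-methylbut-2-enyl)-4,9-dioxobicyclo[3.3.1]non-2-en-7-yl]-2-methylbut-2-enal | COC1=C(CC=C(C)C)C(=O)[C@]2(CC=C(C)C)C[C@H](C/C=C(\C)C=O)C(C)(C)[C@@]1(C(=O)c1ccccc1)C2=O | intermediate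
16 | (1R,5S,7S)-1-benzoyl-7-[(2E)-4-hydroxy-3-methylbut-2-enyl]-2-methoxy-8,8-dimethyl-3,5-bis(3-methylbut-2-enyl)bicyclo[3.3.1]non-2-ene-4,9-dione | COC1=C(CC=C(C)C)C(=O)[C@]2(CC=C(C)C)C[C@H](C/C=C(\C)CO)C(C)(C)[C@@]1(C(=O)c1ccccc1)C2=O | intermediate
17 | (2E)-4-[(1R,5S,7S)-1-benzoyl-2-methoxy-8,8-dimethyl-3,5-bis(3-methylbut-2-enyl)-4,9-dioxobicyclo[3.3.1]non-2-en-7-yl]-2-methylbut-2-enyl acetate | COC1=C(CC=C(C)C)C(=O)[C@]2(CC=C(C)C)C[C@H](C/C=C(\C)COC(C)=O)C(C)(C)[C@@]1(C(=O)c1ccccc1)C2=O | target

## Step count and risks

Total: 12 steps. Longest linear sequence: 11 steps (4 → 5 → 6 → 7 → 8 → 10 → 12 → 13 → 14 → 15 → 16 → 17). The branch from 1 joins at step 5.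

**Step 6 (key step).** The most likely failure is capture of C8 by the more electron-rich C3 instead of C1, which would lead to the inverse ring B and cage. Correcting this needs long equilibration under strong acid, and that is when the prenyl groups are most at risk of protonation and cyclisation onto neighbouring enol oxygens. The fallback removes that limit by carrying allyl groups in place of prenyl groups; it sets out from 1 and returns at 10. Bis-C-allylation of 1 (allyl bromide, aq KOH, 0 °C) should give [3,5-diallyl-2,4,6-trihydroxyphenyl](phenyl)methanone F1. Alkylation of F1 with 7 under the conditions of step 5 should give the diallyl dienone enal F2. F2 has no acid-labile alkene and can be equilibrated with anhydrous CF3SO3H in CH2Cl2 for as long as the drain into the cage needs, giving the diallyl hydroxyadamantane F3. Cross-metathesis of F3 with 2-methylbut-2-ene (second-generation Grubbs catalyst, CH2Cl2, 40 °C) then converts both allyl groups into prenyl groups and gives 10.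

**Step 5.** Poor differentiation of the two enantiotopic faces at each prenylated ring carbon by the chiral ion pair is the main risk, because direct SN2 alkylation offers less organisation than a conjugate addition. Competing O-alkylation is the second. The fallback is a resolution; it sets out from 3 and 7 and returns at 10. Alkylation without a chiral catalyst (LiN(SiMe3)2, THF, 0 °C) should give the racemic dienone enal F4. Step 6 on F4 gives 10 together with its mirror image, the ent-hydroxyadamantane F5. The two are separated by preparative chromatography on a chiral stationary phase; the rigid cage with its free hydroxyl is the best point in the route for this.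

**Step 7.** The released aldehyde may enolise towards C7 before the ylide adds. The exo epimer cannot be corrected later, so this would erode the endo configuration. The ylide may also react sluggishly with the hindered aldehyde next to C8. The fallback traps the aldehyde with a non-basic organocerium reagent; it sets out from 10 and returns at 16. Carboalumination–iodination of prop-2-yn-1-ol (Negishi carboalumination with AlMe3 and Cp2ZrCl2, then I2) gives (E)-3-iodo-2-methylprop-2-en-1-ol F6, which is silylated (t-BuMe2SiCl, imidazole) to (E)-tert-butyl[(3-iodo-2-methylprop-2-enyl)oxy]dimethylsilane F7. F7 is converted into its organocerium reagent (t-BuLi, then CeCl3, THF, −78 °C) and added to 10 that has been deprotonated with LiN(i-Pr)2. This should give the 7-endo C10 carbinol adduct F8 (a vinylogous acid, as a mixture of C10 epimers). Methylation as in step 8 and separation gives its C2 methyl ether F9. Reaction with ClCO2Me and pyridine gives the C10 methyl carbonate F10. Reductive removal of the allylic carbonate through a π-allyl complex of zerovalent palladium (Pd(OAc)2, PBu3, HCO2NH4, THF), with hydride delivered to C10, should give the silyl ether F11. Bu4NF then gives 16. The weak point of this sequence is the regiochemistry of hydride delivery.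

**Step 8.** Little or no preference between the two enol oxygens is to be expected, and the less hindered C4 oxygen may even be favoured, so a large part of the material may be methylated at the wrong oxygen. The fallback replaces the single-pass separation by a demethylation–remethylation loop; it sets out from 12 and returns at 12. The regioisomer that accompanies 13 when 12 is methylated, the C4 methyl ether F12, is collected from the chromatography. Nucleophilic demethylation of this vinylogous ester with LiCl in DMSO at 120 °C returns it to 12, which is methylated again. The simple enol ether in the side chain is a much poorer leaving group and should not be cleaved.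

## Further compounds

F1 | step 6 | [3,5-diallyl-2,4,6-trihydroxyphenyl](phenyl)methanone | O=C(c1ccccc1)c1c(O)c(CC=C)c(O)c(CC=C)c1O
F2 | step 6 | diallyl analogue of 8: 2-{[3-benzoyl-2,4-dihydroxy-6-oxo-1,5-di(prop-2-enyl)cyclohexa-2,4-dien-1-yl]methyl}-3-methylbut-2-enal, configured as 8 | O=C1C(CC=C)=C(O)C(C(=O)c2ccccc2)=C(O)[C@@]1(CC=C)CC(C=O)=C(C)C
F3 | step 6 | diallyl analogue of 10: 1-benzoyl-10-hydroxy-8,8-dimethyl-3,5-di(prop-2-enyl)tricyclo[3.3.1.1(3,7)]decane-2,4,9-trione, configured as 10 | O=C1[C@@]3(CC=C)C(=O)[C@]2(CC=C)C[C@H]([C@@H]3O)C(C)(C)[C@@]1(C(=O)c1ccccc1)C2=O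
F4 | step 5 | racemic 8 | O=C1C(CC=C(C)C)=C(O)C(C(=O)c2ccccc2)=C(O)C1(CC=C(C)C)CC(C=O)=C(C)C
F5 | step 5 | enantiomer of 10 (1S,3S,5R,7R,10R) | O=C1[C@]3(CC=C(C)C)C(=O)[C@@]2(CC=C(C)C)C[C@@H]([C@H]3O)C(C)(C)[C@]1(C(=O)c1ccccc1)C2=O
F6 | step 7 | (E)-3-iodo-2-methylprop-2-en-1-ol | I/C=C(\C)CO
F7 | step 7 | (E)-tert-butyl[(3-iodo-2-methylprop-2-enyl)oxy]dimethylsilane | I/C=C(\C)CO[Si](C)(C)C(C)(C)C
F8 | step 7 | 1-benzoyl-7-[(2E)-4-(tert-butyldimethylsilyloxy)-1-hydroxy-3-methylbut-2-enyl]-2-hydroxy-8,8-dimethyl-3,5-bis(3-methylbut-2-enyl)bicyclo[3.3.1]non-2-ene-4,9-dione (7-endo, C10 epimers) | OC1=C(CC=C(C)C)C(=O)[C@]2(CC=C(C)C)C[C@H](C(O)/C=C(\C)CO[Si](C)(C)C(C)(C)C)C(C)(C)[C@@]1(C(=O)c1ccccc1)C2=O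
F9 | step 7 | C2 methyl ether of F8 | COC1=C(CC=C(C)C)C(=O)[C@]2(CC=C(C)C)C[C@H](C(O)/C=C(\C)CO[Si](C)(C)C(C)(C)C)C(C)(C)[C@@]1(C(=O)c1ccccc1)C2=O
F10 | step 7 | C10 methyl carbonate of F9 | COC1=C(CC=C(C)C)C(=O)[C@]2(CC=C(C)C)C[C@H](C(OC(=O)OC)/C=C(\C)CO[Si](C)(C)C(C)(C)C)C(C)(C)[C@@]1(C(=O)c1ccccc1)C2=O
F11 | step 7 | tert-butyldimethylsilyl ether of 16 | COC1=C(CC=C(C)C)C(=O)[C@]2(CC=C(C)C)C[C@H](C/C=C(\C)CO[Si](C)(C)C(C)(C)C)C(C)(C)[C@@]1(C(=O)c1ccccc1)C2=O
F12 | step 8 | (1S,5S,7R)-1-benzoyl-4-methoxy-7-(2-methoxyethenyl)-8,8-dimethyl-3,5-bis(3-methylbut-2-enyl)bicyclo[3.3.1]non-3-ene-2,9-dione (C4 methyl ether regioisomer of 13, E/Z mixture) | O=C1C(CC=C(C)C)=C(OC)[C@]2(CC=C(C)C)C[C@H](C=COC)C(C)(C)[C@@]1(C(=O)c1ccccc1)C2=O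
A1 | alternative 1 | 1-diazo-3-(2,6-dimethoxycyclohexa-2,5-dien-1-yl)-3-methylbutan-2-one | COC1=CCC=C(OC)C1C(C)(C)C(=O)C=[N+]=[N-]
A2 | alternative 1 | 2,9,9-trimethoxy-8,8-dimethylbicyclo[3.3.1]non-2-en-7-one (single enantiomer) | COC1=CC[C@@H]2CC(=O)C(C)(C)[C@H]1C2(OC)OC
A3 | alternative 2 | 2,4-bis(3-methylbut-2-enyl)-3-(triisopropylsilyloxy)cyclobut-2-en-1-one | O=C1C(CC=C(C)C)=C(O[Si](C(C)C)(C(C)C)C(C)C)C1CC=C(C)C
A4 | alternative 2 | methoxyethyne | COC#C
A5 | alternative 2 | 3-methoxy-4,6-bis(3-methylbut-2-enyl)-5-(triisopropylsilyloxy)phenol | COc1cc(O)c(CC=C(C)C)c(O[Si](C(C)C)(C(C)C)C(C)C)c1CC=C(C)C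
A6 | alternative 3 | cis-fused 7a-hydroxy-1,1-dimethyl-3a-(3-methylbut-2-enyl)-2-[(2E)-4-(tert-butyldimethylsilyloxy)-3-methylbut-2-enyl]hexahydroindene-4,6-dione | O=C1CC(=O)[C@]2(CC=C(C)C)C[C@H](C/C=C(\C)CO[Si](C)(C)C(C)(C)C)C(C)(C)[C@]2(O)C1
A7 | alternative 3 | 7-[(2E)-4-(tert-butyldimethylsilyloxy)-3-methylbut-2-enyl]-8,8-dimethyl-5-(3-methylbut-2-enyl)bicyclo[3.3.1]nonane-2,4,9-trione (C1–H, C3 unsubstituted) | O=C1CC(=O)[C@]2(CC=C(C)C)C[C@H](C/C=C(\C)CO[Si](C)(C)C(C)(C)C)C(C)(C)[C@H]1C2=O
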